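The data were computed for an exercise, and the scatter is random.

Amounts opened the meeting on this flask, whose charge, earlier readings and questions stood before everyone:

| flask | starting material | partner | remark | time |
|---|---|---|---|---|
| beta | 0.050 M | 0.15 M | the very flask that is asked about, followed so far |  |
| flask | 0.050 M | 0.150 M |  | 1.0 h |

beta run (percent of the starting material charged)

| time / min | double product / % | tris adduct / % |
|---|---|---|
| 1.33 | 60 | 6 |
| 4.00 | 88 | 10 |
| 6.00 | 86 | 9 |
| 10.0 | 88 | 12 |
| 15.0 | 90 | 10 |
| 20.0 | 86 | 8 |

(standard deviation of a reading: 2 percentage points)

- equivalents of partner to starting material, everything else as given, that leave most double product at 1.0 h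
- the amount of double product then, in percent of the starting material charged
- the amount of double product with the amounts as given

- the earlier runs were read with a standard deviation of 2 percentage points

The process chemist proposed to average the five readings from 4.00 min on and to count the partner they hold, 2 for each double product and 3 for each tris adduct, which gave 2.05 equivalents as a reading, and she asked that this figure, the partner bound per starting material charged, be kept as the uptake. The kineticist replied that the given flask is charged with 3.00 equivalents, more than the uptake, so that the charge exceeds that reading by about 0.954 equivalents and starting material is the limiting reagent. The chair's own reckoning was to try a charge at the uptake itself, which is lower than the forecast's charge. The forecaster then gave 2.3 equiv (range 2.05 equiv to 3 equiv), with 91% of double product there (87% to 96%) and 88% with the amounts as given (84% to 91%), noting that “1 h allows a slow finish”.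

The flask gives most double product, 98.8%, at 2.10 equiv, and 91.8% with the amounts as given.

    partner → decomposition product (k = 5.60 × 10⁻⁵ s⁻¹)
    partner + single product → double product + released group (k = 0.250 M⁻¹ s⁻¹)
    partner + double product ⇌ tris adduct + released group (K = 0.250, k = 0.240 M⁻¹ s⁻¹)
    starting material + partner → single product + released group (k = 0.450 M⁻¹ s⁻¹)

At that better charge the tris adduct is 0.859%, against 8.23% in the flask as given, and the uptake counts 2.00 equivalents. The neighbour flask charged with 0.037 M of partner holds 0.740 equivalents, less than the uptake, and partner is its limiting reagent, with 0% left at 1.00 h; counted at 1 per single product and 2 per double product, its uptake is 0.738 equivalents, with 45.0% single product beside 14.4% double product.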